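Amounts first: the flask held 0.020 M of each substrate and 0.0500 M of partner, and it ran for 50 h.

common to all: left-handed substrate 0.020 M; right-handed substrate 0.020 M; free catalyst 0.20 mM

| run | partner | racemization catalyst | remark | time |
|---|---|---|---|---|
| north-west | 0.025 M | 1 mM | run made earlier |  |
| west | 0.038 M | 1 mM | run made earlier |  |
| south | 0.050 M | 0.50 mM | run made earlier |  |
| flask | 0.0500 M | 1.0 mM |  | 50 h |

| run | time / h | left-handed product / % | right-handed product / % |
|---|---|---|---|
| north-west | 8.00 | 32.1 | 20.2 |
| north-west | 15.0 | 34.6 | 22.3 |
| north-west | 20.0 | 35.2 | 22.9 |
| north-west | 30.0 | 36.6 | 23.5 |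
| north-west | 40.0 | 36.2 | 24.4 |
| north-west | 48.0 | 37.1 | 24.6 |
| west | 4.00 | 34.5 | 23.4 |
| west | 6.00 | 38.4 | 28.2 |
| west | 10.0 | 43.7 | 32.0 |
| west | 15.0 | 45.4 | 35.1 |
| west | 20.0 | 46.7 | 37.0 |
| west | 30.0 | 47.5 | 36.7 |
| west | 48.0 | 47.5 | 39.6 |
| south | 4.00 | 41.3 | 28.7 |
| south | 12.0 | 47.9 | 40.8 |
| south | 25.0 | 50.4 | 45.9 |
| south | 40.0 | 49.7 | 46.9 |
| south | 48.0 | 50.0 | 47.9 |

(each reading ± 0.5 percentage points)

- free catalyst is single-handed; left-handed substrate and right-handed substrate are mirror images of each other, charged as a racemate, each of them at the stated concentration
- the numbers in the tables scatter by 0.5 percentage points (one standard deviation)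
- an excess is the difference of the two amounts in percent of their sum
- an excess is below zero if the other one leads

1. left-handed product and right-handed product together, in percent of the left-handed substrate and right-handed substrate charged together, at 50 h
2. excess of left-handed product over right-handed product in the product at 50 h
3. whether the exchange between left-handed substrate and right-handed substrate keeps pace with the reaction: how far the product's excess at 50 h gets from its value without exchange to its value with instant exchange (above 80% keeps pace, below 20% hardly takes part, else lags behind)

1. Ceilings. Without exchange, each product can reach 50.0% of the two substrates charged. The north-west run read 61.7% at 48.0 h, where its partner allowed 62.5%, so I took one partner per product. The flask's partner allowed 125%, more than its substrates, so on paper substrate was the limiting reagent there.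

2. The rule. I worked with the fraction left of each substrate's own charge, not with the product made. I divided the logarithm of the fraction left of left-handed substrate by that of right-handed substrate. Early readings gave 1.98 (north-west), 1.86 (west) and 2.05 (south), with mean 1.96. This ratio s is the selectivity factor, read from the runs.

3. Exchange. Exchange refills left-handed substrate and so lowers the ratio. The west run, with 1 mM of racemization catalyst, gave 1.91 at 48.0 h, against 1.86 at 4.00 h. I read no exchange, and I took the south run's right-handed product for the flask's, since the partner charges match.

4. The curve. The start: products form s to one, an excess of 32.5%. The knee: at 12.0 h, right-handed substrate stood at 18.4% of its charge, so left-handed substrate stood at 3.60%, and left-handed product was near its ceiling. The level: at 48.0 h, 4.20% gives 0.198%. I reckoned a yield of 97.8% and an excess of 2.05%. In this reckoning, which leaves exchange out, the curves do not cross; both close on that no-exchange ceiling.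

5. The forecast. It said 97.5%, 2.4% and hardly takes part, on the ground “I see no sign of exchange”. Its excess stood slightly above mine.

6. The flask gave 98.7%, 2.18% and hardly takes part, 3.1% of the way.

    free catalyst → spent catalyst A (k = 1.70 × 10⁻⁸ /s)
    left-handed substrate + racemization catalyst ⇌ right-handed substrate + racemization catalyst, rate k2*[racemization catalyst]*[left-handed substrate] forward; the back reaction follows from the equilibrium constant (k = 0.00600 /M/s)
    partner + free catalyst + left-handed substrate → free catalyst + left-handed product (k = 19.0 /M²/s)
    2 racemization catalyst → spent catalyst B (k = 0.180 /M/s)
    partner ⇌ dormant form (K = 1.00, k = 3.90 × 10⁻⁶ /s)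
    partner + free catalyst + right-handed substrate → free catalyst + right-handed product (k = 9.80 /M²/s)

At 50.0 h, the flask's making of left-handed product used left-handed substrate 240 times as fast as the forward exchange step. The ratio of logarithms in the flask then stood at 1.85, from 0.11% and 2.4% left of the charges. The forecast's excess fails with a smaller partner charge: the neighbour with 0.020 M of partner kept 0.18% of it and stopped at 48.7%. There, 62% of right-handed substrate left gives 38.5% by s, against 41% of left-handed substrate in that flask, and its excess stood at 23.2%.

(Readings and results stem from a simulated flask for an exercise, noise included.)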